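The shift chemist and the development chemist hold the same two runs, in which J turns into L and G goes in by portions, and they disagree over where L goes in the new flask.

| flask | J | G | remark | time |
|---|---|---|---|---|
| west | 0.20 M | 1 mol% (in portions, 4) | run made earlier; portions every 30 min |  |
| east | 0.80 M | 1 mol% (in portions, 4) | run made earlier; portions every 30 min |  |
| flask | 0.40 M | 1 mol% (in portions, 4) | the portions of G follow each other after 30 min, the first at the start | 4.0 h |

- west (time / h: J / %, L / %): 1.33: 47, 38; 2.50: 27, 47; 4.00: 13, 33; 5.00: 8, 29
- east (time / h: J / %, L / %): 0.417: 78, 16; 0.833: 63, 26; 2.00: 29, 34; 5.00: 4, 15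

(readings scatter by 2 percentage points)

- concentration of J at 4.0 h, in M
- concentration of L at 4.0 h, in M
- concentration of Z at 4.0 h, in M

They share one reckoning. After the last portion of G, whatever J and L lose together has left L, so that loss over the logarithmic mean of L and the elapsed time gives L's loss constant. West, from 2.50 h to 5.00 h, gives 0.397 /h. East, from 2.00 h to 5.00 h, gives 0.632 /h. East holds 4.00 times west's c(G), but the constant grew by a factor of 1.59.

The shift chemist keeps one exit, into Z, with a constant between the two, and notes that “it rises less than proportionally with total G”. The development chemist reads two exits side by side: one indifferent to G, with 0.319 /h, and one proportional to c(G), with 39.1 /M/h. Since Z is listed as the other product, she sends the G exit to a product nobody has read. Her Z share, the selectivity for Z, is the G-free constant over the sum of both exits at the flask's c(G): 67.1%. Applied to what the forecast takes from J and L, it gives her c(Z) = 0.169 M.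

The forecast, the shift chemist's, reads c(J) = 0.04 M, c(L) = 0.108 M and c(Z) = 0.252 M.

The flask gives c(J) = 0.0461 M, c(L) = 0.108 M and c(Z) = 0.137 M.

    J → L (k = 0.540 /h)
    G + L → G + E (k = 61.0 /M/h)
    L → Z (k = 0.270 /h)

The forecast's c(Z) is too high by a factor of 1.84, while its c(L) matches. That match belongs to this loading of G: in this flask, with all other amounts and the time held, c(L) has moved by a tenth of itself at 0.8 mol% and at 1.2 mol% of G. The development chemist's Z share of 67.1%, an estimate from the scattered readings, applied to what this flask took from J and L gives 0.165 M, higher than the flask's c(Z). For a neighbour flask charged with 0.16 M of J, her estimate of the Z share is 83.6%, and on that flask's losses it gives 0.0697 M; that flask gives c(Z) = 0.0631 M.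

All runs were generated by integration with constants of no real substance.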